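I start from what Monday's run leaves of its partner.

| flask | solid substrate | partner | remark | time |
|---|---|---|---|---|
| Monday's | 0.041 M | 0.082 M (in portions, 3) | run made earlier; portions every 80 min |  |
| flask | 0.082 M | 0.0820 M (in portions, 3) | the portions of partner follow each other after 80 min, the first at the start | 8.0 d |

- Monday's (time / h: solid substrate / %, target / %, starting material / %): 8.00: 0.7, 4.8, 33.2; 15.0: 0, 12.8, 13.7; 25.0: 0.5, 19.1, 6.2; 30.0: 0, 21.2, 3.5; 40.0: 0, 23.1, 1.8

(readings scatter by 0.5 percentage points)

- what was read earlier has a scatter of 0.5 percentage points, one standard deviation
- at the start none of the solid substrate is in solution
- what has only dissolved of solid substrate counts as not reacted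
- a reading or a percentage of target counts all its forms, free or not
- the reaction counts as stopped when no species that holds the solid substrate changes by six tenths of a point or more over the second half of the time
- starting material means what is dissolved; the solid is not counted in it

- why nothing more happens at 8.0 d, or that something still does (for what has run out or reacted, a solid counts together with what of it has only dissolved) (all of the solid substrate has reacted / it is still moving / the partner has run out first / forward and back rates have come level)
- part of the solid substrate that has turned into other species by 8.0 d (what has only dissolved does not count)
- the target standing at 8.0 d, as a percentage of the solid substrate charged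
- the starting material standing at 8.0 d, as a percentage of the solid substrate charged

Monday's flask and this flask hold the same partner, but this flask holds twice the solid substrate. Monday's last portion goes in at 160 min, earlier than the first reading at 8.00 h. After that I read the loss of starting material as pseudo-first-order, with a constant proportional to c(partner).

Between the first two readings the constant is 0.126 h⁻¹, with 78.7% consumed. Between the last two it is lower, 0.0665 h⁻¹, with 97.5% consumed. That second constant is a rough reading: its readings stand at 3.5% and 1.8%, with a scatter of 0.5 percentage points.

I assume a fixed cost. So c(partner) is the charge minus the partner bill times the substrate consumed. The partner bill, meaning partner spent per solid substrate consumed, then comes to 1.69.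

Monday's flask needs 0.0693 M, less than its charge. This flask needs 0.139 M, more than its charge, so here the partner is the limiting reagent. I commit to a conversion of 59.2%. That leaves 40.8% as starting material or solid, and at Monday's target share gives about 13.9% of target.

The forecast differs from my reckoning: all of the solid substrate has reacted, conversion 99.9%, target 61%, starting material 0.1%. Its ground is this: “After that, the remaining dissolved material drains to target.”

The flask gives: the partner has run out first, with 0% of the partner left. Conversion is 72.5%, target 13.7%, starting material 27.5%.

    intermediate B → target (k = 0.105 h⁻¹)
    partner + intermediate A → side product (k = 10.8 M⁻¹ h⁻¹)
    partner + intermediate A → intermediate B (k = 10.7 M⁻¹ h⁻¹)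
    intermediate A → decomposed reagent (k = 1.01 h⁻¹)
    starting material + partner → intermediate A (k = 3.54 M⁻¹ h⁻¹)
    crystals ⇌ target, rate k6*(cs6 - [target]) while solid is left; crystals form when [target] > cs6 (solubility = 33.0 mM, k = 4.27 h⁻¹)
    solid substrate ⇌ starting material, rate k7*(cs7 - [starting material]) while solid is left; crystals form when [starting material] > cs7 (solubility = 31.0 mM, k = 0.782 h⁻¹)

This flask's own bill is 1.38, lower than Monday's reading, so my conversion falls short by 13 points. The neighbour flask is this flask with 0.21 M of partner. Monday's bill asks 0.139 M there, less than that charge, and leaves 34.0% of the partner. In that neighbour flask the solid substrate stands at 0% and the starting material at 0%, conversion is 100%, and 33% of the partner is left.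

The data were generated by integration from invented constants; noise was put on by code.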